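**Retrosynthetic overview** (guaiane locants: C1 ring-fusion CH, C2 CH2, C3 C=O, C4=C5 enone, C6 CH2, C7 CH bearing C11, C8 CH–O, C9 CH2, C10 CH–CH3)

1. Endgame: C11 acetate and C8 propionate from diol 24; C4 methyl by α-iodination and Stille coupling; enone and C1 configuration by ketal hydrolysis and equilibration; C8–OH from ketone 18; C11 carbinol from the C7 ester.
2. Key disconnection: the seven-membered ring by a formal (4+3) that makes C8–C7 and C10–C1, joining the C8–C9–C10 unit of (E)-crotonoyl(trimethyl)silane 13 to the C1=C5–C6=C7 diene of cyclopentenyl acrylate 7. A light-induced siloxycarbene adds [2+1] to C6=C7, and the cis-dialkenylcyclopropane then rearranges to the cycloheptadiene (strain release).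
3. Enabling feature: the ring C1–C5–C6–C7–C8–C9–C10 is a masked cyclohepta-1,4-diene. The C8 oxygen is an enol oxygen (C8=C9), the C4=C5 enone is the conjugated form of C5=C6, and C7 between them carries a carboxyl-level carbon (C11) that makes C6=C7 an acceptor for a nucleophilic carbene.
4. Ring order: five-membered ring (bought as ketal ketone 1) → transient cyclopropane → seven-membered ring. Absolute configuration comes from the 8-phenylmenthyl ester, which leaves in step 7.

Key step: step 6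

Assumption 1: compounds 1, 4, 5, 8 and 9 are bought.
Assumption 2: the phenyl ring of the 8-phenylmenthyl ester is taken to shield the acrylate as in the usual s-trans, phenyl-stacked model; alcohol 4 is defined as the enantiomer that gives the (R) configuration at the former acrylate β-carbon of cyclopropane 15 and so the natural series.

**Route**

Step 1
Reactants: 1 1,4-dioxaspiro[4.4]nonan-7-one
Product: 3 1,4-dioxaspiro[4.4]non-7-en-7-yl trifluoromethanesulfonate, via lithium enolate 2 (not isolated)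
Conditions: LiN(i-Pr)2, THF, −78 °C; then PhNTf2, −78 → 0 °C; then H2O
Reagents that add atoms: N-phenylbis(trifluoromethanesulfonimide), O=S(=O)(N(c1ccccc1)S(=O)(=O)C(F)(F)F)C(F)(F)F
Why: Kinetic enolate formation and O-triflation (enol triflate synthesis) should take the less hindered α-proton on the side away from the ketal and so place the C5=C1 double bond; no stereocenter is formed.

Step 2
Reactants: 4 5-methyl-2-(2-phenylpropan-2-yl)cyclohexan-1-ol (8-phenylmenthol, the enantiomer that furnishes (5S,8R,8aS)-16 in step 6); 5 prop-2-enoyl chloride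
Product: 6 5-methyl-2-(2-phenylpropan-2-yl)cyclohexyl prop-2-enoate
Conditions: Et3N, DMAP (cat.), CH2Cl2, 0 °C
Reagents that add atoms: none
Why: O-acylation of the secondary alcohol by the acid chloride (nucleophilic acyl substitution) leaves the auxiliary stereocenters untouched.

Step 3
Reactants: 3 1,4-dioxaspiro[4.4]non-7-en-7-yl trifluoromethanesulfonate; 6 5-methyl-2-(2-phenylpropan-2-yl)cyclohexyl prop-2-enoate
Product: 7 5-methyl-2-(2-phenylpropan-2-yl)cyclohexyl (2E)-3-(1,4-dioxaspiro[4.4]non-7-en-7-yl)prop-2-enoate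
Conditions: Pd(OAc)2 (5 mol%), PPh3, Et3N, DMF, 70 °C
Reagents that add atoms: none
Why: Mizoroki–Heck coupling of an enol triflate with an acrylate should give the (E)-dienoate through syn insertion and syn β-hydride elimination.

Step 4
Reactants: 8 1-(trimethylsilyl)ethan-1-one; 9 acetaldehyde
Product: 11 3-hydroxy-1-(trimethylsilyl)butan-1-one (racemic), via lithium enolate 10 (not isolated)
Conditions: LiN(i-Pr)2, THF, −78 °C; then 9, −78 °C; then H2O
Reagents that add atoms: none
Why: Aldol addition of the acylsilane lithium enolate to the aldehyde; the new carbinol centre is racemic and is removed in step 5.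

Step 5
Reactants: 11 3-hydroxy-1-(trimethylsilyl)butan-1-one
Product: 13 (2E)-1-(trimethylsilyl)but-2-en-1-one, via mesylate 12 (not isolated)
Conditions: MsCl, Et3N, CH2Cl2, 0 → 25 °C
Reagents that add atoms: none
Why: Mesylation and E1cB elimination of the β-mesyloxy ketone should give the conjugated enoylsilane with the favoured (E) geometry.

Step 6
Reactants: 7 5-methyl-2-(2-phenylpropan-2-yl)cyclohexyl (2E)-3-(1,4-dioxaspiro[4.4]non-7-en-7-yl)prop-2-enoate; 13 (2E)-1-(trimethylsilyl)but-2-en-1-one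
Product: 16 5-methyl-2-(2-phenylpropan-2-yl)cyclohexyl (5S,8R,8aS)-8-methyl-6-[(trimethylsilyl)oxy]-3,5,8,8a-tetrahydro-1H-spiro[azulene-2,2'-[1,3]dioxolane]-5-carboxylate, via siloxycarbene 14 (not isolated), via divinylcyclopropane 15 (not isolated)
Conditions: 427 nm LEDs, degassed PhMe, 20 °C (13, 3 equiv, added slowly); then 80 °C
Reagents that add atoms: none
Why: Proposed new method: excitation of the n→π* band of enoylsilane 13 should trigger a 1,2-silyl shift from carbon to oxygen (photochemical Brook rearrangement) to give the nucleophilic siloxy(propenyl)carbene 14, which adds to the acceptor C6=C7 bond of 7 ([2+1] closure of the three-membered ring, making C8–C7 and a temporary C8–C6 bond); the cis-2-siloxy-1,2-dialkenylcyclopropane 15 then undergoes the [3,3] divinylcyclopropane (Cope) rearrangement through the boat transition state, which makes C10–C1, breaks C8–C6 and closes the seven-membered ring by three-to-seven ring expansion driven by release of cyclopropane strain. The closest known reactions are the visible-light siloxycarbene cyclopropanation of electron-poor alkenes by acylsilanes and the cyclopropanation/Cope formal (4+3) of alkenylcarbenoids with dienes; new is an alkenyl acylsilane as the carbene source. C7 keeps the trans relation of ester and cyclopentenyl group from the (E)-acrylate, and the boat geometry puts the (E)-methyl at C10 and C2 at C1 on the face of the C7 ester, so C7 and C10 arrive as needed and C1 arrives epimeric (corrected in step 9). The absolute sense is set at the acrylate β-carbon C6, one face of which is shielded by the phenyl ring of the auxiliary, and is relayed to C7, C10 and C1 by the concerted shift. The step needs addition at the α,β- and not the γ,δ-bond (secured by polarity: nucleophilic carbene, acrylate β-carbon, while the γ,δ-bond is trisubstituted and not activated) and passage through the cis-dialkenyl isomer (the trans isomer is a donor–acceptor cyclopropane that should equilibrate by reversible C7–C8 heterolysis at 80 °C).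

Step 7
Reactants: 16 5-methyl-2-(2-phenylpropan-2-yl)cyclohexyl (5S,8R,8aS)-8-methyl-6-[(trimethylsilyl)oxy]-3,5,8,8a-tetrahydro-1H-spiro[azulene-2,2'-[1,3]dioxolane]-5-carboxylate
Product: 18 (5R,8S,8aS)-5-(2-hydroxypropan-2-yl)-8-methyl-3,5,8,8a-tetrahydro-1H-spiro[azulene-2,2'-[1,3]dioxolan]-6(7H)-one, via carbinol silyl enol ether 17 (not isolated)
Conditions: MeLi, CeCl3, THF, −78 → −20 °C; then 10% aq citric acid, 0 °C
Reagents that add atoms: methyllithium, C[Li]
Why: Double addition of the weakly basic methylcerium reagent to the ester (organocerium addition) should build the C11 carbinol and release the auxiliary, and the acidic work-up hydrolyses the silyl enol ether regiospecifically to the C8 ketone; C7 is not touched and no stereocenter is formed.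

Step 8
Reactants: 18 (5R,8S,8aS)-5-(2-hydroxypropan-2-yl)-8-methyl-3,5,8,8a-tetrahydro-1H-spiro[azulene-2,2'-[1,3]dioxolan]-6(7H)-one
Product: 19 (5S,6R,8S,8aS)-5-(2-hydroxypropan-2-yl)-8-methyl-3,5,6,7,8,8a-hexahydro-1H-spiro[azulene-2,2'-[1,3]dioxolan]-6-ol
Conditions: LiBH(s-Bu)3, THF, −78 °C; then H2O
Reagents that add atoms: none
Why: Ketone reduction with a bulky borohydride: hydride should enter the C8 carbonyl from the face opposite the adjacent C7 carbinol arm and the C10 methyl group, which places the new hydroxyl cis to the C7 substituent (8R).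

Step 9
Reactants: 19 (5S,6R,8S,8aS)-5-(2-hydroxypropan-2-yl)-8-methyl-3,5,6,7,8,8a-hexahydro-1H-spiro[azulene-2,2'-[1,3]dioxolan]-6-ol
Product: 22 (5S,6R,8S,8aR)-6-hydroxy-5-(2-hydroxypropan-2-yl)-8-methyl-4,5,6,7,8,8a-hexahydroazulen-2(1H)-one, via deconjugated ketone 20 (not isolated), via ring-fusion epimer 21 (not isolated)
Conditions: 1 M HCl, THF, 25 °C; then DBU, PhMe, 60 °C
Reagents that add atoms: water, O
Why: Acid hydrolysis of the dioxolane and then enolisation should move C5=C6 into conjugation (C4=C5) and, through the cross-conjugated dienolate, equilibrate C1 to the epimer in which the C10 methyl and the C1–C2 bond are trans (thermodynamic control, relief of the cis-1,2 interaction).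

Step 10
Reactants: 22 (5S,6R,8S,8aR)-6-hydroxy-5-(2-hydroxypropan-2-yl)-8-methyl-4,5,6,7,8,8a-hexahydroazulen-2(1H)-one
Product: 23 (5S,6R,8S,8aR)-6-hydroxy-5-(2-hydroxypropan-2-yl)-3-iodo-8-methyl-4,5,6,7,8,8a-hexahydroazulen-2(1H)-one
Conditions: I2, pyridine, CH2Cl2, 25 °C
Reagents that add atoms: iodine, [I][I]
Why: α-Iodination of the enone by pyridine conjugate addition, iodination of the enolate and elimination, which can occur only at C4.

Step 11
Reactants: 23 (5S,6R,8S,8aR)-6-hydroxy-5-(2-hydroxypropan-2-yl)-3-iodo-8-methyl-4,5,6,7,8,8a-hexahydroazulen-2(1H)-one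
Product: 24 (5S,6R,8S,8aR)-6-hydroxy-5-(2-hydroxypropan-2-yl)-3,8-dimethyl-4,5,6,7,8,8a-hexahydroazulen-2(1H)-one
Conditions: Me4Sn, Pd2(dba)3 (cat.), AsPh3, CuI, NMP, 60 °C
Reagents that add atoms: tetramethylstannane, C[Sn](C)(C)C
Why: Stille coupling of the α-iodoenone should install the C4 methyl group without moving the alkene; the stereocenters are remote and untouched.

Step 12
Reactants: 24 (5S,6R,8S,8aR)-6-hydroxy-5-(2-hydroxypropan-2-yl)-3,8-dimethyl-4,5,6,7,8,8a-hexahydroazulen-2(1H)-one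
Product: 25 (5S,6R,8S,8aR)-5-(2-hydroxypropan-2-yl)-3,8-dimethyl-2-oxo-1,2,4,5,6,7,8,8a-octahydroazulen-6-yl propanoate
Conditions: (EtCO)2O, pyridine, DMAP (cat.), CH2Cl2, 0 °C
Reagents that add atoms: propanoic anhydride, CCC(=O)OC(=O)CC
Why: DMAP-catalysed acylation should be selective for the secondary C8 hydroxyl over the tertiary C11 hydroxyl for steric reasons; C8 keeps its configuration because the C–O bond is not broken.

Step 13
Reactants: 25 (5S,6R,8S,8aR)-5-(2-hydroxypropan-2-yl)-3,8-dimethyl-2-oxo-1,2,4,5,6,7,8,8a-octahydroazulen-6-yl propanoate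
Product: 26 (5S,6R,8S,8aR)-5-(2-acetoxypropan-2-yl)-3,8-dimethyl-2-oxo-1,2,4,5,6,7,8,8a-octahydroazulen-6-yl propanoate
Conditions: Ac2O, Et3N, DMAP (1 equiv), CH2Cl2, 40 °C
Reagents that add atoms: acetic anhydride, CC(=O)OC(C)=O
Why: Acetylation of the tertiary alcohol through the N-acetylpyridinium salt (Steglich-type acylation); no stereocenter is affected.

**Compound list**

1 | 1,4-dioxaspiro[4.4]nonan-7-one | O=C1CCC2(C1)OCCO2 | starting material
2 | lithium 1,4-dioxaspiro[4.4]non-7-en-7-olate | [Li]OC1=CCC2(C1)OCCO2 | intermediate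
3 | 1,4-dioxaspiro[4.4]non-7-en-7-yl trifluoromethanesulfonate | O=S(=O)(OC1=CCC2(C1)OCCO2)C(F)(F)F | intermediate
4 | 5-methyl-2-(2-phenylpropan-2-yl)cyclohexan-1-ol (8-phenylmenthol, one enantiomer; the SMILES of 4 and its esters omit the auxiliary stereocenters) | OC1CC(C)CCC1C(C)(C)c1ccccc1 | starting material
5 | prop-2-enoyl chloride | C=CC(Cl)=O | starting material
6 | 5-methyl-2-(2-phenylpropan-2-yl)cyclohexyl prop-2-enoate | C=CC(=O)OC1CC(C)CCC1C(C)(C)c1ccccc1 | intermediate
7 | 5-methyl-2-(2-phenylpropan-2-yl)cyclohexyl (2E)-3-(1,4-dioxaspiro[4.4]non-7-en-7-yl)prop-2-enoate | O=C(/C=C/C1=CCC2(C1)OCCO2)OC1CC(C)CCC1C(C)(C)c1ccccc1 | intermediate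
8 | 1-(trimethylsilyl)ethan-1-one | CC(=O)[Si](C)(C)C | starting material
9 | acetaldehyde | CC=O | starting material
10 | lithium 1-(trimethylsilyl)ethen-1-olate | [Li]OC(=C)[Si](C)(C)C | intermediate
11 | 3-hydroxy-1-(trimethylsilyl)butan-1-one (racemic) | CC(O)CC(=O)[Si](C)(C)C | intermediate
12 | 4-oxo-4-(trimethylsilyl)butan-2-yl methanesulfonate (racemic) | CC(CC(=O)[Si](C)(C)C)OS(C)(=O)=O | intermediate
13 | (2E)-1-(trimethylsilyl)but-2-en-1-one | C/C=C/C(=O)[Si](C)(C)C | intermediate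
14 | (2E)-1-[(trimethylsilyl)oxy]but-2-en-1-ylidene (singlet carbene) | C/C=C/[C]O[Si](C)(C)C | intermediate
15 | 5-methyl-2-(2-phenylpropan-2-yl)cyclohexyl (1S,2R,3R)-3-(1,4-dioxaspiro[4.4]non-7-en-7-yl)-2-[(1E)-prop-1-en-1-yl]-2-[(trimethylsilyl)oxy]cyclopropane-1-carboxylate | C[Si](C)(C)O[C@@]1(/C=C/C)[C@@H](C(=O)OC2CC(C)CCC2C(C)(C)c2ccccc2)[C@@H]1C1=CCC2(C1)OCCO2 | intermediate
16 | 5-methyl-2-(2-phenylpropan-2-yl)cyclohexyl (5S,8R,8aS)-8-methyl-6-[(trimethylsilyl)oxy]-3,5,8,8a-tetrahydro-1H-spiro[azulene-2,2'-[1,3]dioxolane]-5-carboxylate | C[Si](C)(C)OC1=C[C@H](C)[C@@H]2CC3(OCCO3)CC2=C[C@@H]1C(=O)OC1CC(C)CCC1C(C)(C)c1ccccc1 | intermediate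
17 | 2-[(5R,8R,8aS)-8-methyl-6-[(trimethylsilyl)oxy]-3,5,8,8a-tetrahydro-1H-spiro[azulene-2,2'-[1,3]dioxolan]-5-yl]propan-2-ol | C[Si](C)(C)OC1=C[C@H](C)[C@@H]2CC3(OCCO3)CC2=C[C@@H]1C(C)(C)O | intermediate
18 | (5R,8S,8aS)-5-(2-hydroxypropan-2-yl)-8-methyl-3,5,8,8a-tetrahydro-1H-spiro[azulene-2,2'-[1,3]dioxolan]-6(7H)-one | O=C1C[C@H](C)[C@@H]2CC3(OCCO3)CC2=C[C@@H]1C(C)(C)O | intermediate
19 | (5S,6R,8S,8aS)-5-(2-hydroxypropan-2-yl)-8-methyl-3,5,6,7,8,8a-hexahydro-1H-spiro[azulene-2,2'-[1,3]dioxolan]-6-ol | O[C@@H]1C[C@H](C)[C@@H]2CC3(OCCO3)CC2=C[C@@H]1C(C)(C)O | intermediate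
20 | (5S,6R,8S,8aS)-6-hydroxy-5-(2-hydroxypropan-2-yl)-8-methyl-3,5,6,7,8,8a-hexahydroazulen-2(1H)-one | O[C@@H]1C[C@H](C)[C@@H]2CC(=O)CC2=C[C@@H]1C(C)(C)O | intermediate
21 | (5S,6R,8S,8aS)-6-hydroxy-5-(2-hydroxypropan-2-yl)-8-methyl-4,5,6,7,8,8a-hexahydroazulen-2(1H)-one | O[C@@H]1C[C@H](C)[C@@H]2CC(=O)C=C2C[C@@H]1C(C)(C)O | intermediate
22 | (5S,6R,8S,8aR)-6-hydroxy-5-(2-hydroxypropan-2-yl)-8-methyl-4,5,6,7,8,8a-hexahydroazulen-2(1H)-one | O[C@@H]1C[C@H](C)[C@H]2CC(=O)C=C2C[C@@H]1C(C)(C)O | intermediate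
23 | (5S,6R,8S,8aR)-6-hydroxy-5-(2-hydroxypropan-2-yl)-3-iodo-8-methyl-4,5,6,7,8,8a-hexahydroazulen-2(1H)-one | O[C@@H]1C[C@H](C)[C@H]2CC(=O)C(I)=C2C[C@@H]1C(C)(C)O | intermediate
24 | (5S,6R,8S,8aR)-6-hydroxy-5-(2-hydroxypropan-2-yl)-3,8-dimethyl-4,5,6,7,8,8a-hexahydroazulen-2(1H)-one | O[C@@H]1C[C@H](C)[C@H]2CC(=O)C(C)=C2C[C@@H]1C(C)(C)O | intermediate
25 | (5S,6R,8S,8aR)-5-(2-hydroxypropan-2-yl)-3,8-dimethyl-2-oxo-1,2,4,5,6,7,8,8a-octahydroazulen-6-yl propanoate | CCC(=O)O[C@@H]1C[C@H](C)[C@H]2CC(=O)C(C)=C2C[C@@H]1C(C)(C)O | intermediate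
26 | (5S,6R,8S,8aR)-5-(2-acetoxypropan-2-yl)-3,8-dimethyl-2-oxo-1,2,4,5,6,7,8,8a-octahydroazulen-6-yl propanoate | CCC(=O)O[C@@H]1C[C@H](C)[C@H]2CC(=O)C(C)=C2C[C@@H]1C(C)(C)OC(C)=O | target

**Count and risks**

Total step count: 13. Longest linear sequence: 10 steps (1, 3, 6, 7, 8, 9, 10, 11, 12, 13).

Most likely to fail:

Step 6 (bears the label). What may go wrong: photoisomerisation of the enoylsilane double bond or an intramolecular hydrogen shift in the carbene may outrun the bimolecular addition, and shielding of the acrylate face by the auxiliary may be incomplete. The fallback uses known chemistry, thermal transfer of an alkoxy(alkenyl)carbene from chromium to an acceptor alkene followed by the same Cope rearrangement, and runs from 7 back to 18. Condensation of bought (CO)5Cr=C(OMe)CH3 with 9 (Et3N, Me3SiCl) gives pentacarbonyl[(2E)-1-methoxybut-2-en-1-ylidene]chromium F1. Heating 7 (auxiliary of the appropriate handedness) with F1 (THF, 80 °C, sealed vessel) should give the methyl enol ether 5-methyl-2-(2-phenylpropan-2-yl)cyclohexyl (5S,8R,8aS)-6-methoxy-8-methyl-3,5,8,8a-tetrahydro-1H-spiro[azulene-2,2'-[1,3]dioxolane]-5-carboxylate F2. MeLi/CeCl3 converts its ester into 2-[(5R,8R,8aS)-6-methoxy-8-methyl-3,5,8,8a-tetrahydro-1H-spiro[azulene-2,2'-[1,3]dioxolan]-5-yl]propan-2-ol F3, and dilute oxalic acid in wet THF cleaves the enol ether to 18.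

Step 7. What may go wrong: proton abstraction at the doubly allylic C7–H may compete with addition to the shielded ester carbonyl (erosion of C7 or stalling), and the β,γ-unsaturated ketone may slip into conjugation during work-up. The fallback carries the carboxyl group on a slimmer auxiliary and runs from 3 back to 18. Bought trans-2-phenylcyclohexan-1-ol (the enantiomer leading to 18) is acylated with 5 to trans-2-phenylcyclohexyl prop-2-enoate F4. Heck coupling with 3 gives trans-2-phenylcyclohexyl (2E)-3-(1,4-dioxaspiro[4.4]non-7-en-7-yl)prop-2-enoate F5. The sequence of step 6 gives trans-2-phenylcyclohexyl (5S,8R,8aS)-8-methyl-6-[(trimethylsilyl)oxy]-3,5,8,8a-tetrahydro-1H-spiro[azulene-2,2'-[1,3]dioxolane]-5-carboxylate F6. Its less hindered carbonyl should take up MeMgBr at −78 °C, and cold buffered work-up followed at once by the reduction of step 8 passes through 18 without storing it.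

Step 9. What may go wrong: the free tertiary carbinol may ionise in the acid (loss of water), and proton exchange at the ring-fusion carbon may stop short of full conversion. The fallback acylates both hydroxyl groups before the ketal is opened and runs from 19 to 26. Compound 19 is propionylated to (5S,6R,8S,8aS)-5-(2-hydroxypropan-2-yl)-8-methyl-3,5,6,7,8,8a-hexahydro-1H-spiro[azulene-2,2'-[1,3]dioxolan]-6-yl propanoate F7 and acetylated to (5S,6R,8S,8aS)-5-(2-acetoxypropan-2-yl)-8-methyl-3,5,6,7,8,8a-hexahydro-1H-spiro[azulene-2,2'-[1,3]dioxolan]-6-yl propanoate F8. Hydrolysis and DBU equilibration then give (5S,6R,8S,8aR)-5-(2-acetoxypropan-2-yl)-8-methyl-2-oxo-1,2,4,5,6,7,8,8a-octahydroazulen-6-yl propanoate F9; any ring-fusion epimer is separated and returned to the DBU equilibration. Iodination gives (5S,6R,8S,8aR)-5-(2-acetoxypropan-2-yl)-3-iodo-8-methyl-2-oxo-1,2,4,5,6,7,8,8a-octahydroazulen-6-yl propanoate F10, and Stille methylation gives 26.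

Further compounds
F1 | step 6 | pentacarbonyl[(2E)-1-methoxybut-2-en-1-ylidene]chromium | C/C=C/C(OC)=[Cr](=C=O)(=C=O)(=C=O)(=C=O)=C=O
F2 | step 6 | 5-methyl-2-(2-phenylpropan-2-yl)cyclohexyl (5S,8R,8aS)-6-methoxy-8-methyl-3,5,8,8a-tetrahydro-1H-spiro[azulene-2,2'-[1,3]dioxolane]-5-carboxylate | COC1=C[C@H](C)[C@@H]2CC3(OCCO3)CC2=C[C@@H]1C(=O)OC1CC(C)CCC1C(C)(C)c1ccccc1
F3 | step 6 | 2-[(5R,8R,8aS)-6-methoxy-8-methyl-3,5,8,8a-tetrahydro-1H-spiro[azulene-2,2'-[1,3]dioxolan]-5-yl]propan-2-ol | COC1=C[C@H](C)[C@@H]2CC3(OCCO3)CC2=C[C@@H]1C(C)(C)O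
F4 | step 7 | trans-2-phenylcyclohexyl prop-2-enoate (one enantiomer; the SMILES of F4–F6 omit the stereocenters of this auxiliary) | C=CC(=O)OC1CCCCC1c1ccccc1
F5 | step 7 | trans-2-phenylcyclohexyl (2E)-3-(1,4-dioxaspiro[4.4]non-7-en-7-yl)prop-2-enoate | O=C(/C=C/C1=CCC2(C1)OCCO2)OC1CCCCC1c1ccccc1
F6 | step 7 | trans-2-phenylcyclohexyl (5S,8R,8aS)-8-methyl-6-[(trimethylsilyl)oxy]-3,5,8,8a-tetrahydro-1H-spiro[azulene-2,2'-[1,3]dioxolane]-5-carboxylate | C[Si](C)(C)OC1=C[C@H](C)[C@@H]2CC3(OCCO3)CC2=C[C@@H]1C(=O)OC1CCCCC1c1ccccc1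
F7 | step 9 | (5S,6R,8S,8aS)-5-(2-hydroxypropan-2-yl)-8-methyl-3,5,6,7,8,8a-hexahydro-1H-spiro[azulene-2,2'-[1,3]dioxolan]-6-yl propanoate | CCC(=O)O[C@@H]1C[C@H](C)[C@@H]2CC3(OCCO3)CC2=C[C@@H]1C(C)(C)O
F8 | step 9 | (5S,6R,8S,8aS)-5-(2-acetoxypropan-2-yl)-8-methyl-3,5,6,7,8,8a-hexahydro-1H-spiro[azulene-2,2'-[1,3]dioxolan]-6-yl propanoate | CCC(=O)O[C@@H]1C[C@H](C)[C@@H]2CC3(OCCO3)CC2=C[C@@H]1C(C)(C)OC(C)=O
F9 | step 9 | (5S,6R,8S,8aR)-5-(2-acetoxypropan-2-yl)-8-methyl-2-oxo-1,2,4,5,6,7,8,8a-octahydroazulen-6-yl propanoate | CCC(=O)O[C@@H]1C[C@H](C)[C@H]2CC(=O)C=C2C[C@@H]1C(C)(C)OC(C)=O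
F10 | step 9 | (5S,6R,8S,8aR)-5-(2-acetoxypropan-2-yl)-3-iodo-8-methyl-2-oxo-1,2,4,5,6,7,8,8a-octahydroazulen-6-yl propanoate | CCC(=O)O[C@@H]1C[C@H](C)[C@H]2CC(=O)C(I)=C2C[C@@H]1C(C)(C)OC(C)=O
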